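**Plan**
- Retrosynthesis: the dioxolane and both silyl ethers come off last, and the C7–H bond is cut back to a C7 ketone. Ring A is then cut at C1–C2 and C5–C6 (cycloaddition–aromatisation), the ynone at C7–C(alkyne) (Weinreb amide plus ethynyl Grignard), and the chain at the C8–O(aryl) bond (Mitsunobu).
- Enabling feature: ring A carries OH para (C4) and OMe meta (C3) to C7. A 1-dimethylamino-2-methoxy-3-silyloxybutadiene supplies ring A C2–C5 in exactly this pattern when it adds to an ynone whose carbonyl is C7 and whose alkyne carbons become C1 and C6.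
- Forward: ring B is bought as acetosyringone and masked as its dioxolane. The C9–C8–C(=O) chain from (R)-glycerate is etherified onto it and extended by the two alkyne carbons. Ring A is then built on the finished ynone, and reduction and deprotection follow.
- Stereochemistry: C8 (S) comes from methyl (R)-glycerate by SN2 inversion in the Mitsunobu step. C7 (R, erythro) comes from chelation-controlled Zn(BH4)2 reduction directed by C8.

Key step: step 9

Remarks: C7 is the carbinol carbon, C8 the carbon bearing the aryl ether, C9 the CH2OH carbon; ring A is the 4-hydroxy-3-methoxyphenyl ring, ring B the 4-acetyl-2,6-dimethoxyphenyl ring; TBS = tert-butyldimethylsilyl. The target is the (7R,8S) erythro isomer.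
Assumption: aminomethylenation of methoxyacetone by DMF dimethyl acetal is taken to occur at the more acidic methoxy-bearing CH2; any isomer formed at the methyl group would be removed by distillation.

**Step 1**
Reactants: 1 acetosyringone
Product: 2 2,6-dimethoxy-4-(2-methyl-1,3-dioxolan-2-yl)phenol
Conditions: HOCH2CH2OH (excess), p-TsOH·H2O (cat.), toluene, reflux, Dean–Stark; NaHCO3 wash
Reagents that add atoms: ethylene glycol, OCCO
Why: Acid-catalysed ketalisation with azeotropic removal of water should drive the aryl methyl ketone to its dioxolane while the phenol stays free for the later etherification.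

**Step 2**
Reactants: 3 methyl (R)-2,2-dimethyl-1,3-dioxolane-4-carboxylate
Product: 4 methyl (R)-2,3-dihydroxypropanoate
Conditions: 80% aq. AcOH, 40 °C; toluene azeotrope
Reagents that add atoms: none
Why: Acid-catalysed acetonide hydrolysis frees the diol without touching the methyl ester or the stereocentre.

**Step 3**
Reactants: 4 methyl (R)-2,3-dihydroxypropanoate
Product: 5 methyl (R)-3-(tert-butyldimethylsilyloxy)-2-hydroxypropanoate
Conditions: TBSCl (1.05 equiv), imidazole, CH2Cl2, 0 °C
Reagents that add atoms: tert-butyldimethylsilyl chloride, CC(C)(C)[Si](C)(C)Cl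
Why: Selective silyl ether formation at the primary hydroxyl is expected because the secondary α-hydroxy ester position is both more hindered and less nucleophilic.

**Step 4**
Reactants: 5 methyl (R)-3-(tert-butyldimethylsilyloxy)-2-hydroxypropanoate; 2 2,6-dimethoxy-4-(2-methyl-1,3-dioxolan-2-yl)phenol
Product: 6 methyl (S)-3-(tert-butyldimethylsilyloxy)-2-[2,6-dimethoxy-4-(2-methyl-1,3-dioxolan-2-yl)phenoxy]propanoate
Conditions: PPh3, DIAD, toluene, 0 °C → rt
Reagents that add atoms: none
Why: Mitsunobu etherification of an α-hydroxy ester with a phenol of pKa near 10 proceeds by SN2 displacement of the oxyphosphonium group, so C8 is inverted from R to S, and the carbonyl-activated centre should accept the di-ortho-substituted phenol.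

**Step 5**
Reactants: 6 methyl (S)-3-(tert-butyldimethylsilyloxy)-2-[2,6-dimethoxy-4-(2-methyl-1,3-dioxolan-2-yl)phenoxy]propanoate
Product: 7 (S)-3-(tert-butyldimethylsilyloxy)-2-[2,6-dimethoxy-4-(2-methyl-1,3-dioxolan-2-yl)phenoxy]-N-methoxy-N-methylpropanamide
Conditions: MeNH(OMe)·HCl, i-PrMgCl, THF, −20 °C → 0 °C
Reagents that add atoms: N,O-dimethylhydroxylamine hydrochloride, CNOC.Cl
Why: Ester aminolysis by the chloromagnesium amide of N,O-dimethylhydroxylamine (direct Weinreb amide formation) runs below 0 °C, where this weakly basic amide should not deprotonate C8.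

**Step 6**
Reactants: 7 (S)-3-(tert-butyldimethylsilyloxy)-2-[2,6-dimethoxy-4-(2-methyl-1,3-dioxolan-2-yl)phenoxy]-N-methoxy-N-methylpropanamide
Product: 9 (S)-5-(tert-butyldimethylsilyloxy)-4-[2,6-dimethoxy-4-(2-methyl-1,3-dioxolan-2-yl)phenoxy]pent-1-yn-3-one, via bromomagnesium hemiaminal chelate 8 (not isolated)
Conditions: HC≡CMgBr, THF, −20 °C → 0 °C; inverse quench into cold aq. citric acid/Et2O, rapid extraction
Reagents that add atoms: ethynylmagnesium bromide, C#C[Mg]Br
Why: In this Weinreb ketone synthesis the alkynyl Grignard adds once to give a stable magnesium chelate that releases the ynone only on the cold acidic quench, which also carries the liberated hydroxylamine into the aqueous phase before it can add to the ynone.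

**Step 7**
Reactants: 10 methoxyacetone; 11 N,N-dimethylformamide dimethyl acetal
Product: 12 (3Z)-4-(dimethylamino)-3-methoxybut-3-en-2-one
Conditions: neat, 100 °C, MeOH distilled off; Kugelrohr distillation
Reagents that add atoms: none
Why: Aminomethylenation of an activated methylene ketone (enaminone formation) is driven by loss of methanol, and the favoured geometry places NMe2 trans to the acetyl group, as the diene requires.

**Step 8**
Reactants: 12 (3Z)-4-(dimethylamino)-3-methoxybut-3-en-2-one
Product: 14 (1Z)-1-(dimethylamino)-2-methoxy-3-(tert-butyldimethylsilyloxy)buta-1,3-diene, via potassium dienolate 13 (not isolated)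
Conditions: KN(SiMe3)2, THF, −78 °C; then TBSCl, −78 °C → rt; filtration under argon, distillation
Reagents that add atoms: tert-butyldimethylsilyl chloride, CC(C)(C)[Si](C)(C)Cl
Why: Kinetic deprotonation of the methyl group of a vinylogous amide followed by O-silylation (silyl enol ether formation) is the standard entry to 1-amino-3-silyloxybutadienes and leaves the enamine geometry unchanged.

**Step 9**
Reactants: 14 (1Z)-1-(dimethylamino)-2-methoxy-3-(tert-butyldimethylsilyloxy)buta-1,3-diene; 9 (S)-5-(tert-butyldimethylsilyloxy)-4-[2,6-dimethoxy-4-(2-methyl-1,3-dioxolan-2-yl)phenoxy]pent-1-yn-3-one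
Product: 16 (S)-3-(tert-butyldimethylsilyloxy)-1-[4-(tert-butyldimethylsilyloxy)-3-methoxyphenyl]-2-[2,6-dimethoxy-4-(2-methyl-1,3-dioxolan-2-yl)phenoxy]propan-1-one, via aminocyclohexadiene cycloadduct 15 (not isolated)
Conditions: 14 (1.5 equiv), toluene, −20 °C → rt; then SiO2, CH2Cl2, rt
Reagents that add atoms: none
Why: The electron-rich diene and the electron-poor terminal ynone combine in a normal-electron-demand Diels–Alder reaction, concerted but asynchronous, in which the diene CH2 terminus bonds to the alkyne β-carbon (ring A C5–C6) and the amino-bearing carbon to the α-carbon (ring A C1–C2). The closest known reaction type is the cycloaddition of 1-amino-3-silyloxybutadienes with alkynyl ketones and esters, whose 1,4-cyclohexadiene adducts lose the amine to give aryl silyl ethers. Ring A closes in this intermolecular (4+2) mode with both ring bonds formed in one operation, and the vinylogous elimination of dimethylamine from 15 on silica, driven by aromatisation, leaves OMe at C3 and OTBS at C4. No stereocentre is created, since the aminated sp3 carbon of 15 is transient and C8 is a spectator. The selectivity required is regiochemical and is secured by matched polarisation: the amino and silyloxy donors both raise the coefficient at the CH2 terminus while the ketone makes the alkyne β-carbon the electrophilic end. Because the medium is neutral and the amine is released only onto silica, the base-sensitive α-aryloxy ketone centre C8 should survive.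

**Step 10**
Reactants: 16 (S)-3-(tert-butyldimethylsilyloxy)-1-[4-(tert-butyldimethylsilyloxy)-3-methoxyphenyl]-2-[2,6-dimethoxy-4-(2-methyl-1,3-dioxolan-2-yl)phenoxy]propan-1-one
Product: 17 (1R,2S)-3-(tert-butyldimethylsilyloxy)-1-[4-(tert-butyldimethylsilyloxy)-3-methoxyphenyl]-2-[2,6-dimethoxy-4-(2-methyl-1,3-dioxolan-2-yl)phenoxy]propan-1-ol
Conditions: Zn(BH4)2, Et2O, −20 °C → 0 °C; aq. NH4Cl
Reagents that add atoms: none
Why: In this chelation-controlled (Cram-chelate) reduction zinc bridges the C7 carbonyl oxygen and the C8 aryloxy oxygen, the C9 silyl ether being a poor ligand, and hydride enters from the face of the C8 hydrogen to give the (7R,8S) erythro alcohol.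

**Step 11**
Reactants: 17 (1R,2S)-3-(tert-butyldimethylsilyloxy)-1-[4-(tert-butyldimethylsilyloxy)-3-methoxyphenyl]-2-[2,6-dimethoxy-4-(2-methyl-1,3-dioxolan-2-yl)phenoxy]propan-1-ol
Product: 18 (1R,2S)-2-[2,6-dimethoxy-4-(2-methyl-1,3-dioxolan-2-yl)phenoxy]-1-(4-hydroxy-3-methoxyphenyl)propane-1,3-diol
Conditions: Bu4NF, AcOH, THF, 0 °C → rt
Reagents that add atoms: none
Why: Fluoride-mediated desilylation cleaves both the aryl and the primary alkyl TBS ether, and the acetic acid buffer keeps the liberated phenoxide from starting quinone-methide chemistry at C7.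

**Step 12**
Reactants: 18 (1R,2S)-2-[2,6-dimethoxy-4-(2-methyl-1,3-dioxolan-2-yl)phenoxy]-1-(4-hydroxy-3-methoxyphenyl)propane-1,3-diol
Product: 19 1-[4-[(1R,2S)-1,3-dihydroxy-1-(4-hydroxy-3-methoxyphenyl)propan-2-yl]oxy-3,5-dimethoxyphenyl]ethan-1-one (CNP0242981.1)
Conditions: 0.2 M HCl, THF/H2O (4:1), 0 °C → rt; NaHCO3
Reagents that add atoms: water, O
Why: Acid-catalysed ketal hydrolysis of the aryl methyl dioxolane proceeds in dilute aqueous acid at or below room temperature, conditions expected to be too mild to ionise the benzylic C7 hydroxyl.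

**Compound list**
1 | acetosyringone, 1-(4-hydroxy-3,5-dimethoxyphenyl)ethan-1-one | CC(=O)c1cc(OC)c(O)c(OC)c1 | starting material
2 | 2,6-dimethoxy-4-(2-methyl-1,3-dioxolan-2-yl)phenol | COc1cc(C2(C)OCCO2)cc(OC)c1O | intermediate
3 | methyl (R)-2,2-dimethyl-1,3-dioxolane-4-carboxylate | COC(=O)[C@H]1COC(C)(C)O1 | starting material
4 | methyl (R)-2,3-dihydroxypropanoate | COC(=O)[C@@H](CO)O | intermediate
5 | methyl (R)-3-(tert-butyldimethylsilyloxy)-2-hydroxypropanoate | COC(=O)[C@@H](CO[Si](C)(C)C(C)(C)C)O | intermediate
6 | methyl (S)-3-(tert-butyldimethylsilyloxy)-2-[2,6-dimethoxy-4-(2-methyl-1,3-dioxolan-2-yl)phenoxy]propanoate | COC(=O)[C@H](CO[Si](C)(C)C(C)(C)C)Oc1c(OC)cc(C2(C)OCCO2)cc1OC | intermediate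
7 | (S)-3-(tert-butyldimethylsilyloxy)-2-[2,6-dimethoxy-4-(2-methyl-1,3-dioxolan-2-yl)phenoxy]-N-methoxy-N-methylpropanamide | CON(C)C(=O)[C@H](CO[Si](C)(C)C(C)(C)C)Oc1c(OC)cc(C2(C)OCCO2)cc1OC | intermediate
8 | bromomagnesium (4S)-5-(tert-butyldimethylsilyloxy)-4-[2,6-dimethoxy-4-(2-methyl-1,3-dioxolan-2-yl)phenoxy]-3-[methoxy(methyl)amino]pent-1-yn-3-olate, both C3 epimers | C#CC(O[Mg]Br)(N(C)OC)[C@H](CO[Si](C)(C)C(C)(C)C)Oc1c(OC)cc(C2(C)OCCO2)cc1OC | intermediate (not isolated)
9 | (S)-5-(tert-butyldimethylsilyloxy)-4-[2,6-dimethoxy-4-(2-methyl-1,3-dioxolan-2-yl)phenoxy]pent-1-yn-3-one | C#CC(=O)[C@H](CO[Si](C)(C)C(C)(C)C)Oc1c(OC)cc(C2(C)OCCO2)cc1OC | intermediate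
10 | methoxyacetone | COCC(C)=O | starting material
11 | N,N-dimethylformamide dimethyl acetal | COC(OC)N(C)C | starting material
12 | (3Z)-4-(dimethylamino)-3-methoxybut-3-en-2-one | CN(C)/C=C(\OC)C(C)=O | intermediate
13 | potassium (3Z)-4-(dimethylamino)-3-methoxybuta-1,3-dien-2-olate | CN(C)/C=C(\OC)C(=C)[O-].[K+] | intermediate (not isolated)
14 | (1Z)-1-(dimethylamino)-2-methoxy-3-(tert-butyldimethylsilyloxy)buta-1,3-diene | CN(C)/C=C(\OC)C(=C)O[Si](C)(C)C(C)(C)C | intermediate
15 | (2S)-3-(tert-butyldimethylsilyloxy)-1-[4-(tert-butyldimethylsilyloxy)-6-(dimethylamino)-5-methoxycyclohexa-1,4-dien-1-yl]-2-[2,6-dimethoxy-4-(2-methyl-1,3-dioxolan-2-yl)phenoxy]propan-1-one, both epimers at the aminated ring carbon | CN(C)C1C(C(=O)[C@H](CO[Si](C)(C)C(C)(C)C)Oc2c(OC)cc(C3(C)OCCO3)cc2OC)=CCC(O[Si](C)(C)C(C)(C)C)=C1OC | intermediate (not isolated)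
16 | (S)-3-(tert-butyldimethylsilyloxy)-1-[4-(tert-butyldimethylsilyloxy)-3-methoxyphenyl]-2-[2,6-dimethoxy-4-(2-methyl-1,3-dioxolan-2-yl)phenoxy]propan-1-one | COc1cc(C(=O)[C@H](CO[Si](C)(C)C(C)(C)C)Oc2c(OC)cc(C3(C)OCCO3)cc2OC)ccc1O[Si](C)(C)C(C)(C)C | intermediate
17 | (1R,2S)-3-(tert-butyldimethylsilyloxy)-1-[4-(tert-butyldimethylsilyloxy)-3-methoxyphenyl]-2-[2,6-dimethoxy-4-(2-methyl-1,3-dioxolan-2-yl)phenoxy]propan-1-ol | COc1cc([C@@H](O)[C@H](CO[Si](C)(C)C(C)(C)C)Oc2c(OC)cc(C3(C)OCCO3)cc2OC)ccc1O[Si](C)(C)C(C)(C)C | intermediate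
18 | (1R,2S)-2-[2,6-dimethoxy-4-(2-methyl-1,3-dioxolan-2-yl)phenoxy]-1-(4-hydroxy-3-methoxyphenyl)propane-1,3-diol | COc1cc([C@@H](O)[C@H](CO)Oc2c(OC)cc(C3(C)OCCO3)cc2OC)ccc1O | intermediate
19 | 1-[4-[(1R,2S)-1,3-dihydroxy-1-(4-hydroxy-3-methoxyphenyl)propan-2-yl]oxy-3,5-dimethoxyphenyl]ethan-1-one | COc1cc([C@@H](O)[C@H](CO)Oc2c(OC)cc(C(C)=O)cc2OC)ccc1O | target

**Step count and risks**
Total: 12 steps. Longest linear sequence: 9 steps (steps 2, 3, 4, 5, 6, 9, 10, 11, 12, from glycerate 3). Ring B phenol 2 (1 step) and diene 14 (2 steps) are made in parallel.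

Steps most likely to fail:

1. Step 9. The 2-methoxy group may slow the cycloaddition enough for hydrolysis of the diene to compete. Dimethylamine released on aromatisation may add to unreacted ynone, epimerise C8 or trigger β-elimination of silanol from C9. Fallback: ring A is introduced intact by aryl-metal acylation, setting out from Weinreb amide 7 and returning at ketone 16. Commercial 4-bromo-2-methoxyphenol is silylated (TBSCl, imidazole, DMF) to (4-bromo-2-methoxyphenoxy)(tert-butyl)dimethylsilane F1. Magnesium insertion (Mg, LiCl, THF) gives [4-(tert-butyldimethylsilyloxy)-3-methoxyphenyl]magnesium bromide F2. F2 is added to 7 at −20 °C → 0 °C (Weinreb ketone synthesis), and a cold buffered quench should deliver 16; the Grignard reagent is chosen over the aryllithium to limit deprotonation at C8.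

2. Step 6. N,O-Dimethylhydroxylamine liberated on work-up may add in conjugate fashion to the terminal ynone, and enolisation at C8 may cause epimerisation or loss of the C9 silyloxy group. Fallback: the ynone is reached through the aldehyde oxidation level with no amine present, setting out from ester 6 and returning at ynone 9. Reduction with i-Bu2AlH (CH2Cl2, −78 °C) should give (S)-3-(tert-butyldimethylsilyloxy)-2-[2,6-dimethoxy-4-(2-methyl-1,3-dioxolan-2-yl)phenoxy]propanal F3. Addition of HC≡CMgBr (THF, −78 °C) gives (4S)-5-(tert-butyldimethylsilyloxy)-4-[2,6-dimethoxy-4-(2-methyl-1,3-dioxolan-2-yl)phenoxy]pent-1-yn-3-ol F4 as a mixture of carbinol epimers. Oxidation with Dess–Martin periodinane (NaHCO3, CH2Cl2, 0 °C) converges both epimers on 9.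

3. Step 10. Facial selectivity may be poor if the hindered di-ortho-substituted aryloxy oxygen binds zinc weakly, so that the open-chain (Felkin-type) pathway delivers threo alcohol. Fallback: stereocontrol is moved from substrate chelation to the catalyst, setting out from ketone 16 and returning at alcohol 17 with no new compound. Asymmetric transfer hydrogenation with RuCl[(S,S)-TsDPEN](p-cymene) (cat.) and HCO2H/Et3N in CH2Cl2 at rt should deliver hydride to the face that gives the (7R) carbinol, by analogy with α-heteroatom-substituted aryl ketones. Any material epimerised at C8 would emerge as the separable threo diastereomer and would not erode the enantiopurity of the erythro product.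

**Further compounds**
F1 | step 9 | (4-bromo-2-methoxyphenoxy)(tert-butyl)dimethylsilane | COc1cc(Br)ccc1O[Si](C)(C)C(C)(C)C
F2 | step 9 | [4-(tert-butyldimethylsilyloxy)-3-methoxyphenyl]magnesium bromide | COc1cc([Mg]Br)ccc1O[Si](C)(C)C(C)(C)C
F3 | step 6 | (S)-3-(tert-butyldimethylsilyloxy)-2-[2,6-dimethoxy-4-(2-methyl-1,3-dioxolan-2-yl)phenoxy]propanal | O=C[C@H](CO[Si](C)(C)C(C)(C)C)Oc1c(OC)cc(C2(C)OCCO2)cc1OC
F4 | step 6 | (4S)-5-(tert-butyldimethylsilyloxy)-4-[2,6-dimethoxy-4-(2-methyl-1,3-dioxolan-2-yl)phenoxy]pent-1-yn-3-ol, both C3 epimers | C#CC(O)[C@H](CO[Si](C)(C)C(C)(C)C)Oc1c(OC)cc(C2(C)OCCO2)cc1OC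
F0 | step 10 | none | none
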